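## Retrosynthetic overview

1. Target ⇐ its 5‑O‑silyl ether, by buffered fluoride in the same flask.
2. 5‑O‑silyl lactone ⇐ 4'‑O‑silyl dihydrochalcone + cinnamaldehyde. The dihydropyranone ring, the only ring made, is closed by C‑cinnamoylation of the acylphloroglucinol nucleus and lactonisation (C3'–Cβ bond, then 2'‑O–acyl bond), as in the presumed biogenesis. It is run as one chiral‑carbene‑catalysed oxidative formal [3+3] that sets C4.
3. 4'‑O‑silyl dihydrochalcone ⇐ free dihydrochalcone. The silyl group blocks the para oxygen, so lactonisation can give only the 8‑acyl chromanone, not the 6‑acyl isomer.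
4. Dihydrochalcone ⇐ phloroglucinol + 3‑(4‑methoxyphenyl)propanenitrile (Hoesch). Both benzene rings are bought; the lactone ring is formed last.

Assumption: the SMILES encodes (4S); the (5aS,10bR) triazolium is taken to give 4S on a face‑shielding model that I could not check against a measured case, so if the first batch shows 4R the commercial (5aR,10bS) antipode is used with nothing else changed.

## Route

Step 1
Reactants: 1 phloroglucinol; 2 3‑(4‑methoxyphenyl)propanenitrile
Product: 4 2',4',6'‑trihydroxy‑4‑methoxydihydrochalcone [1‑(2,4,6‑trihydroxyphenyl)‑3‑(4‑methoxyphenyl)propan‑1‑one], via ketiminium chloride 3 (not isolated)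
Conditions: HCl (g), ZnCl2 (0.2 equiv), dry Et2O, 0 °C, 24 h; then H2O, reflux, 2 h
Reagents that add atoms: water, O; hydrogen chloride, Cl (stays only in intermediate 3)
Why: Hoesch reaction, in which the HCl/ZnCl2‑activated nitrile acylates the C3‑symmetric, highly nucleophilic phloroglucinol once only because the ketiminium salt deactivates the ring, and hydrolysis of that salt gives the aryl ketone; no stereocentre is formed.

Step 2
Reactants: 4 2',4',6'‑trihydroxy‑4‑methoxydihydrochalcone
Product: 5 1‑[2,6‑dihydroxy‑4‑(triisopropylsilyloxy)phenyl]‑3‑(4‑methoxyphenyl)propan‑1‑one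
Conditions: TIPSCl (1.05 equiv), imidazole (2.2 equiv), DMF, −20 → 0 °C
Reagents that add atoms: triisopropylsilyl chloride, CC(C)[Si](Cl)(C(C)C)C(C)C
Why: Regioselective O‑silylation, in which the 4'‑OH is the most acidic phenol and the only one neither hydrogen‑bonded to nor flanked by the ketone, so the bulky silyl chloride takes it and leaves the 2'‑OH as the only oxygen that can later close the lactone; no stereocentre is formed.

Step 3
Reactants: 5 1‑[2,6‑dihydroxy‑4‑(triisopropylsilyloxy)phenyl]‑3‑(4‑methoxyphenyl)propan‑1‑one; 6 (E)‑cinnamaldehyde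
Product: 8 (4S)‑5,7‑dihydroxy‑8‑[3‑(4‑methoxyphenyl)propanoyl]‑4‑phenylchroman‑2‑one (target), via 5‑O‑TIPS lactone 7 (not isolated)
Conditions: (5aS,10bR)‑2‑mesityl‑5a,10b‑dihydro‑4H,6H‑indeno[2,1‑b][1,2,4]triazolo[4,3‑d][1,4]oxazin‑2‑ium chloride (10 mol %), DBU (20 mol %), 3,3',5,5'‑tetra‑tert‑butyl‑4,4'‑diphenoquinone (1.2 equiv), 6 (1.2 equiv), toluene, rt, 16 h; then TBAF (1.2 equiv), AcOH (1.5 equiv), THF, 0 °C, 30 min, same flask; pH 6 buffer work‑up
Reagents that add atoms: none
Why: Proposed new method: the carbene converts 6 into a Breslow intermediate that the quinone oxidises to a catalyst‑bound α,β‑unsaturated acyl azolium, the phenoxide of 5 adds through C3' (the only free, doubly oxygen‑activated ring carbon) to the β‑carbon on the face left open by the aminoindane, which sets C4 as S, and the neighbouring 2'‑OH, the only ortho oxygen not silylated, closes the δ‑lactone and releases the carbene (closest known reaction type: the oxidative NHC‑catalysed formal [3+3] Michael addition–lactonisation of enals with 2‑naphthols and 1,3‑dicarbonyls, a Coates–Claisen‑type annulation), after which acetic‑acid‑buffered fluoride cleaves the aryl silyl ether without opening the lactone or touching C4.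

## Compound list

1 | phloroglucinol (benzene‑1,3,5‑triol) | Oc1cc(O)cc(O)c1 | starting material
2 | 3‑(4‑methoxyphenyl)propanenitrile | COc1ccc(CCC#N)cc1 | starting material
3 | 1‑(2,4,6‑trihydroxyphenyl)‑3‑(4‑methoxyphenyl)propan‑1‑iminium chloride | COc1ccc(CCC(=[NH2+])c2c(O)cc(O)cc2O)cc1.[Cl-] | intermediate
4 | 1‑(2,4,6‑trihydroxyphenyl)‑3‑(4‑methoxyphenyl)propan‑1‑one | COc1ccc(CCC(=O)c2c(O)cc(O)cc2O)cc1 | intermediate
5 | 1‑[2,6‑dihydroxy‑4‑(triisopropylsilyloxy)phenyl]‑3‑(4‑methoxyphenyl)propan‑1‑one | COc1ccc(CCC(=O)c2c(O)cc(O[Si](C(C)C)(C(C)C)C(C)C)cc2O)cc1 | intermediate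
6 | (E)‑cinnamaldehyde | O=C/C=C/c1ccccc1 | starting material
7 | (4S)‑7‑hydroxy‑8‑[3‑(4‑methoxyphenyl)propanoyl]‑4‑phenyl‑5‑(triisopropylsilyloxy)chroman‑2‑one | COc1ccc(CCC(=O)c2c(O)cc(O[Si](C(C)C)(C(C)C)C(C)C)c3c2OC(=O)C[C@H]3c2ccccc2)cc1 | intermediate
8 | (4S)‑5,7‑dihydroxy‑8‑[3‑(4‑methoxyphenyl)propanoyl]‑4‑phenylchroman‑2‑one | COc1ccc(CCC(=O)c2c(O)cc(O)c3c2OC(=O)C[C@H]3c2ccccc2)cc1 | target

## Step count and risks

Total step count: 3. Longest linear sequence: 3 (1 → 4 → 5 → 8).

The route has three steps, so all three are ranked, most risky first.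

Step 3 (asymmetric annulation). The risks are O‑cinnamoylation of the chelated phenol instead of C‑attack, a second annulation at C6, low ee, or the opposite sense of induction. The fallback sets out from 5 and gives up asymmetric catalysis for resolution. Compound 5 is condensed with benzaldehyde and Meldrum's acid (Et3N, MeCN, 80 °C, or preformed benzylidene Meldrum's acid with catalytic Yb(OTf)3); Michael addition, lactonisation with loss of acetone, and decarboxylation give the racemic 5‑O‑TIPS lactone F1, with the same regiochemistry because the 4'‑oxygen is still blocked. Preparative chiral SFC separates the (4S)‑enantiomer from the (4R)‑enantiomer F2, which is discarded. The (4S)‑enantiomer is 7, where the fallback comes back to the route, and it is desilylated with TBAF/AcOH as in the second half of step 3.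

Step 2 (mono‑silylation). The risks are bis‑silylation, or a TIPS ether that is too bulky or too labile for the annulation. The fallback sets out from 4 and changes both the protecting group and the way it is put on. A Mitsunobu etherification (BnOH, PPh3, DIAD, THF, 0 °C) alkylates only the most acidic, non‑chelated 4'‑OH and gives the 4'‑O‑benzyl dihydrochalcone F3. This is annulated with 6 under the step 3 carbene conditions to the (4S)‑5‑O‑benzyl lactone F4. Hydrogenolysis (H2 1 atm, Pd/C, EtOAc, rt; the chelated aryl ketone, the lactone and C4 are untouched) comes back to the route at 8.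

Step 1 (Hoesch acylation). The risks are a sluggish nitrile or incomplete hydrolysis of the ketiminium salt. The fallback sets out from 1 and replaces the nitrile by the free acid: a direct Friedel–Crafts C‑acylation of 1 with 3‑(4‑methoxyphenyl)propanoic acid in neat BF3·OEt2 (85 °C, 2 h, then aqueous NaOAc) comes back to the route at 4 and makes no new compound (F0).

## Further compounds

F1 | step 3 | rac‑7‑hydroxy‑8‑[3‑(4‑methoxyphenyl)propanoyl]‑4‑phenyl‑5‑(triisopropylsilyloxy)chroman‑2‑one | COc1ccc(CCC(=O)c2c(O)cc(O[Si](C(C)C)(C(C)C)C(C)C)c3c2OC(=O)CC3c2ccccc2)cc1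
F2 | step 3 | (4R)‑7‑hydroxy‑8‑[3‑(4‑methoxyphenyl)propanoyl]‑4‑phenyl‑5‑(triisopropylsilyloxy)chroman‑2‑one | COc1ccc(CCC(=O)c2c(O)cc(O[Si](C(C)C)(C(C)C)C(C)C)c3c2OC(=O)C[C@@H]3c2ccccc2)cc1
F3 | step 2 | 1‑[4‑(benzyloxy)‑2,6‑dihydroxyphenyl]‑3‑(4‑methoxyphenyl)propan‑1‑one | COc1ccc(CCC(=O)c2c(O)cc(OCc3ccccc3)cc2O)cc1
F4 | step 2 | (4S)‑5‑(benzyloxy)‑7‑hydroxy‑8‑[3‑(4‑methoxyphenyl)propanoyl]‑4‑phenylchroman‑2‑one | COc1ccc(CCC(=O)c2c(O)cc(OCc4ccccc4)c3c2OC(=O)C[C@H]3c2ccccc2)cc1
F0 | step 1 | none | none
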